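**Retrosynthetic overview**

1. The target is all-E (3S,4S,3'S,4'S)-7,8-didehydro-β,β-carotene-3,4,3',4'-tetrol. It is cut at C11=C12 and C11'=C12' into an acetylenic C15 phosphonium salt, the C10 trienedial and an olefinic C15 phosphonium salt (two Wittig reactions), with four silyl ethers removed last.
2. The strategy rests on the C7≡C8 triple bond, which joins the tetrasubstituted ring carbon C6 (between the C1 gem-dimethyl group and the C5 methyl group) to the methyl-bearing alkene carbon C9. It is traced back to a ketone in which C6 and C9 sit on one carbonyl carbon, and the missing carbon is inserted by a 1,2-alkenyl shift in an alkylidene carbene.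
3. The ketone comes from 1,2-addition of an E-configured C4 vinyllithium (hydrozirconation–iodination of silylated but-2-yn-1-ol, then I–Li exchange) to the silylated ring aldehyde, followed by oxidation.
4. The ring aldehyde comes from safranal by C3=C4 epoxidation, anti hydrolysis to the trans-diol, resolution and silylation. The same aldehyde gives the olefinic C15 half by a vinylogous Horner–Wadsworth–Emmons reaction.
5. No ring is formed in the route: both cyclohexene rings are carried in from safranal. Each (3S,4S) pair is fixed in relative sense by the epoxide opening and in absolute sense by the resolution.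

Key step: step 9

Remark: carotenoid numbering is used (ring C1–C6, chain C7–C15, primed numbers for the olefinic half); the SMILES is read as trans-(3S,4S) diols in both rings and E at every chain double bond. TBS = tert-butyldimethylsilyl.

**Route**

Step 1
Reactants: 1 safranal
Product: 2 rac-3,4-epoxysafranal (2,4,4-trimethyl-7-oxabicyclo[4.1.0]hept-2-ene-3-carbaldehyde)
Conditions: dimethyldioxirane (1.1 equiv, ca. 0.07 M in acetone), 0 °C, dark
Reagents that add atoms: dimethyldioxirane, CC1(C)OO1
Why: Electrophilic dioxirane epoxidation should take the cis-disubstituted C3=C4 bond, which is far less hindered and less deactivated than the tetrasubstituted formyl-bearing C5=C6 bond, while the neutral reagent avoids the Baeyer–Villiger oxidation of the aldehyde that a peracid would invite; the epoxide can only be cis-fused and forms as a racemate.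

Step 2
Reactants: 2 rac-3,4-epoxysafranal
Product: 3 rac-trans-3,4-dihydroxy-2,6,6-trimethylcyclohex-1-ene-1-carbaldehyde
Conditions: HClO4 (5 mol %), THF/H2O 3:1, 0 °C to rt
Reagents that add atoms: water, O
Why: Acid-catalysed SN2-type anti opening of the epoxide by water gives the trans-diol whichever epoxide carbon is attacked, so the relative trans configuration of C3 and C4 is set here (still racemic), and the acceptor-substituted diene disfavours an allyl cation that could leak to the cis-diol.

Step 3
Reactants: 3 rac-trans-3,4-dihydroxy-2,6,6-trimethylcyclohex-1-ene-1-carbaldehyde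
Product: 4 (3S,4S)-3,4-dihydroxy-2,6,6-trimethylcyclohex-1-ene-1-carbaldehyde
Conditions: preparative supercritical-fluid chromatography on a chiral stationary phase (amylose tris(3,5-dimethylphenylcarbamate) on silica), CO2/MeOH, 35 °C
Reagents that add atoms: none
Why: Resolution by enantioselective chromatography: hydrogen-bond-donating diols are generally well discriminated on polysaccharide carbamate phases, and a physical separation avoids the basic ester cleavage of a covalent resolution, which would invite vinylogous β-elimination of the C3 oxygen (the collapse of 3-oxygenated cyclocitrals to safranal); the absolute configuration of C3 and C4 is fixed by collecting the (3S,4S) enantiomer, to be assigned by circular dichroism against calculation or by X-ray analysis.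

Step 4
Reactants: 4 (3S,4S)-3,4-dihydroxy-2,6,6-trimethylcyclohex-1-ene-1-carbaldehyde
Product: 5 (3S,4S)-3,4-bis(tert-butyldimethylsilyloxy)-2,6,6-trimethylcyclohex-1-ene-1-carbaldehyde
Conditions: TBSOTf (2.6 equiv), 2,6-lutidine (4 equiv), CH2Cl2, −78 °C to −20 °C
Reagents that add atoms: tert-butyldimethylsilyl trifluoromethanesulfonate, CC(C)(C)[Si](C)(C)OS(=O)(=O)C(F)(F)F
Why: Silyl triflate silylation with a hindered pyridine base should cover both secondary hydroxyls, including the allylic C4 hydroxyl beside the C5 methyl group, at low temperature and without a base strong enough to remove C4–H; no stereocentre is touched.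

Step 5
Reactants: 6 but-2-yn-1-ol
Product: 7 tert-butyl(but-2-yn-1-yloxy)dimethylsilane
Conditions: TBSCl, imidazole, CH2Cl2, rt
Reagents that add atoms: tert-butyldimethylsilyl chloride, CC(C)(C)[Si](C)(C)Cl
Why: Standard imidazole-mediated silylation of a primary propargylic alcohol.

Step 6
Reactants: 7 tert-butyl(but-2-yn-1-yloxy)dimethylsilane
Product: 9 (E)-tert-butyl[(3-iodobut-2-en-1-yl)oxy]dimethylsilane, via alkenylzirconocene chloride 8 (not isolated)
Conditions: Cp2Zr(H)Cl (2.0 equiv), THF, 50 °C, 1 h; then I2, THF, 0 °C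
Reagents that add atoms: iodine, II
Why: Hydrozirconation–iodination: Zr–H adds syn, excess reagent at 50 °C equilibrates the regioisomers to the one with zirconium on C3 beside the small methyl group, and iodinolysis of the C–Zr bond with retention gives the E iodide in which iodine is trans to the CH2O group.

Step 7
Reactants: 9 (E)-tert-butyl[(3-iodobut-2-en-1-yl)oxy]dimethylsilane; 5 (3S,4S)-3,4-bis(tert-butyldimethylsilyloxy)-2,6,6-trimethylcyclohex-1-ene-1-carbaldehyde
Product: 11 (2E)-1-[(3S,4S)-3,4-bis(tert-butyldimethylsilyloxy)-2,6,6-trimethylcyclohex-1-en-1-yl]-4-(tert-butyldimethylsilyloxy)-2-methylbut-2-en-1-ol (both carbinol epimers), via vinyllithium 10 (not isolated)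
Conditions: 9 (1.3 equiv), t-BuLi (2.6 equiv), Et2O, −78 °C; then 5, −78 °C to −30 °C; H2O
Reagents that add atoms: none
Why: Iodine–lithium exchange is stereoretentive, and 1,2-addition of the vinyllithium to the ring aldehyde, which has no α-hydrogen, at −78 °C (the carbonyl addition used for damascone-type skeletons) should outrun γ-deprotonation; the new carbinol centre forms as a mixture of epimers that is erased in step 8.

Step 8
Reactants: 11 the doubly allylic carbinol
Product: 12 (2E)-1-[(3S,4S)-3,4-bis(tert-butyldimethylsilyloxy)-2,6,6-trimethylcyclohex-1-en-1-yl]-4-(tert-butyldimethylsilyloxy)-2-methylbut-2-en-1-one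
Conditions: Dess–Martin periodinane (1.5 equiv), NaHCO3, CH2Cl2, 0 °C to rt
Reagents that add atoms: none
Why: Dess–Martin oxidation of the doubly allylic secondary alcohol under buffered, non-acidic conditions gives the cross-conjugated ketone; there is no α-hydrogen to epimerise, and the E alkene and the silyl ethers are unaffected.

Step 9
Reactants: 12 the ring alkenyl ketone; 13 trimethylsilyldiazomethane (1.5 equiv, solution in hexanes)
Product: 17 tert-butyl{[(2E)-5-[(3S,4S)-3,4-bis(tert-butyldimethylsilyloxy)-2,6,6-trimethylcyclohex-1-en-1-yl]-3-methylpent-2-en-4-yn-1-yl]oxy}dimethylsilane, via lithio(trimethylsilyl)diazomethane 14 (not isolated), via diazoalkene 15 (not isolated), via alkylidene carbene 16 (not isolated)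
Conditions: n-BuLi (1.4 equiv), THF, −78 °C; then 12, −78 °C to rt, then 50 °C until N2 evolution ends; H2O
Reagents that add atoms: none
Why: The lithiated diazo compound 14 adds to the carbonyl group of 12, which has no α-hydrogen, and the lithium alkoxide loses Me3SiOLi in a Peterson-type elimination to give diazoalkene 15; loss of N2 leaves alkylidene carbene 16, in which an sp2 substituent moves from the former carbonyl carbon to the carbene carbon, so that C7≡C8 and the second bond of the new carbon (C8–C9 if the butenyl group migrates, C6–C7 if the ring alkenyl group migrates) are formed and one carbon is inserted between C6 and C9. The closest known reaction is the Colvin rearrangement of diaryl and aryl alkenyl ketones with lithiated trimethylsilyldiazomethane, a Fritsch–Buttenberg–Wiechell-type 1,2-shift. No ring is closed and no stereocentre is made; the (3S,4S) silyl ethers are remote spectators. The step needs carbonyl addition in preference to conjugate addition or γ-deprotonation, which the low temperature, the α-methyl group on the enone and the twisted, poorly conjugated ring enone should favour. It also needs 1,2-shift in preference to 1,5 C–H insertion, which is secured because both carbene substituents are alkenyl groups of high migratory aptitude, the only 1,5 C–H bonds in reach are primary ones of ring methyl groups (the least reactive class), and C11–H lies trans to the carbene across C9=C10. Either migration gives the same enyne 17, and an alkenyl group migrates with its geometry intact, so C9=C10 stays E.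

Step 10
Reactants: 17 the tris-TBS acetylenic C15 enyne
Product: 18 (2E)-5-[(3S,4S)-3,4-bis(tert-butyldimethylsilyloxy)-2,6,6-trimethylcyclohex-1-en-1-yl]-3-methylpent-2-en-4-yn-1-ol
Conditions: HF·pyridine, pyridine, THF, 0 °C
Reagents that add atoms: none
Why: Steric differentiation of silyl ethers: buffered HF·pyridine cleaves the unhindered primary allylic ether much faster than the two hindered secondary ring ethers, and the buffered medium does not ionise the allylic C4–O bond.

Step 11
Reactants: 18 the acetylenic C15 alcohol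
Product: 19 acetylenic C15 allylic bromide
Conditions: CBr4 (1.3 equiv), PPh3 (1.3 equiv), CH2Cl2, 0 °C, dark
Reagents that add atoms: carbon tetrabromide, BrC(Br)(Br)Br
Why: Appel reaction: bromide displaces the primary oxyphosphonium group in an SN2 step under neutral conditions, so neither the 9E geometry nor the acid-labile allylic C4 ether is put at risk (an acidic PPh3·HBr protocol is avoided for that reason).

Step 12
Reactants: 19 acetylenic C15 allylic bromide
Product: 20 acetylenic C15 triphenylphosphonium bromide
Conditions: PPh3 (1.5 equiv), EtOAc, rt, dark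
Reagents that add atoms: triphenylphosphine, c1ccc(cc1)P(c1ccccc1)c1ccccc1
Why: SN2 quaternisation of PPh3 by the primary allylic bromide at room temperature keeps the 9E enyne geometry, and the salt should separate from ethyl acetate.

Step 13
Reactants: 20 acetylenic C15 triphenylphosphonium bromide; 21 (2E,4E,6E)-2,7-dimethylocta-2,4,6-trienedial (3 equiv)
Product: 23 (2E,4E,6E,8E,10E)-13-[(3S,4S)-3,4-bis(tert-butyldimethylsilyloxy)-2,6,6-trimethylcyclohex-1-en-1-yl]-2,7,11-trimethyltrideca-2,4,6,8,10-pentaen-12-ynal, via phosphonium ylide 22 (not isolated)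
Conditions: NaOMe (1.1 equiv, 1 M in MeOH, slow addition), CH2Cl2, 0 °C to rt, argon, dark; chromatography
Reagents that add atoms: none
Why: Wittig reaction of a semistabilised allylic ylide: generating the ylide slowly in the presence of excess dialdehyde should favour mono-olefination (the product aldehyde is less electrophilic than 21) and keep the ylide lifetime short, and the new C11=C12 bond is expected mainly E, the hindered Z isomer being removed by chromatography.

Step 14
Reactants: 5 the bis-TBS ring aldehyde; 24 triethyl 3-methyl-4-phosphonocrotonate (sold as an E/Z mixture; E isomer drawn)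
Product: 26 ethyl (2E,4E)-5-[(3S,4S)-3,4-bis(tert-butyldimethylsilyloxy)-2,6,6-trimethylcyclohex-1-en-1-yl]-3-methylpenta-2,4-dienoate, via lithiated phosphonate 25 (not isolated)
Conditions: 24 (1.5 equiv), n-BuLi (1.4 equiv), THF/DMPU, −78 °C; then 5, −78 °C to 0 °C
Reagents that add atoms: none
Why: Vinylogous Horner–Wadsworth–Emmons reaction: the delocalised phosphonate anion attacks the hindered aldehyde through its phosphorus-bearing carbon to give the E C7'=C8' bond, and the tiglate-type E geometry at C9'=C10' is the thermodynamically preferred one (the minor 9'Z ester is removed by chromatography).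

Step 15
Reactants: 26 the C15 dienoate
Product: 27 (2E,4E)-5-[(3S,4S)-3,4-bis(tert-butyldimethylsilyloxy)-2,6,6-trimethylcyclohex-1-en-1-yl]-3-methylpenta-2,4-dien-1-ol
Conditions: i-Bu2AlH (2.5 equiv), CH2Cl2, −78 °C; aq. potassium sodium tartrate
Reagents that add atoms: none
Why: 1,2-Reduction of the dienoate to the allylic alcohol by the aluminium hydride at low temperature leaves the silyl ethers and the alkene geometry unchanged.

Step 16
Reactants: 27 the olefinic C15 alcohol
Product: 28 olefinic C15 allylic bromide
Conditions: CBr4 (1.3 equiv), PPh3 (1.3 equiv), CH2Cl2, 0 °C, dark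
Reagents that add atoms: carbon tetrabromide, BrC(Br)(Br)Br
Why: Appel reaction under neutral conditions, chosen because the C4' silyl ether is allylic to a triene and would ionise under acid.

Step 17
Reactants: 28 olefinic C15 allylic bromide
Product: 29 olefinic C15 triphenylphosphonium bromide
Conditions: PPh3 (1.5 equiv), EtOAc, rt, dark
Reagents that add atoms: triphenylphosphine, c1ccc(cc1)P(c1ccccc1)c1ccccc1
Why: SN2 quaternisation of PPh3 by the primary allylic bromide.

Step 18
Reactants: 29 olefinic C15 triphenylphosphonium bromide (1.3 equiv); 23 the acetylenic C25 aldehyde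
Product: 31 (3S,4S,3'S,4'S)-3,4,3',4'-tetrakis(tert-butyldimethylsilyloxy)-7,8-didehydro-β,β-carotene (all-E), via phosphonium ylide 30 (not isolated)
Conditions: NaOMe (1.4 equiv, 1 M in MeOH), CH2Cl2, 0 °C to rt, argon, dark; chromatography
Reagents that add atoms: none
Why: Wittig reaction of the allylic ylide with the polyenal forms C11'=C12'; a mixture rich in the E isomer is expected and the hindered 11'Z isomer is separated (or converted to E by gentle warming in the dark), while iodine and prolonged heating are avoided to protect the 9E bond next to the alkyne.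

Step 19
Reactants: 31 the tetra-TBS carotenoid
Product: 32 (3S,4S,3'S,4'S)-7,8-didehydro-β,β-carotene-3,4,3',4'-tetrol (all-E), the target
Conditions: Bu4NF (8 equiv), THF, rt to 40 °C, argon, dark; chromatography on deactivated silica
Reagents that add atoms: none
Why: Fluoride-mediated desilylation under non-acidic conditions removes all four secondary silyl ethers without ionising the allylic C4–O and C4'–O bonds, so the four stereocentres are released unchanged.

**Compound list**

1 | safranal (2,6,6-trimethylcyclohexa-1,3-diene-1-carbaldehyde) | CC1=C(C=O)C(C)(C)CC=C1 | starting material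
2 | rac-3,4-epoxysafranal (2,4,4-trimethyl-7-oxabicyclo[4.1.0]hept-2-ene-3-carbaldehyde; racemic, cis-fused) | CC1=C(C=O)C(C)(C)CC2OC12 | intermediate
3 | rac-trans-3,4-dihydroxy-2,6,6-trimethylcyclohex-1-ene-1-carbaldehyde (both enantiomers shown) | CC1=C(C=O)C(C)(C)C[C@H](O)[C@H]1O.CC1=C(C=O)C(C)(C)C[C@@H](O)[C@@H]1O | intermediate
4 | (3S,4S)-3,4-dihydroxy-2,6,6-trimethylcyclohex-1-ene-1-carbaldehyde | CC1=C(C=O)C(C)(C)C[C@H](O)[C@H]1O | intermediate
5 | (3S,4S)-3,4-bis(tert-butyldimethylsilyloxy)-2,6,6-trimethylcyclohex-1-ene-1-carbaldehyde | CC1=C(C=O)C(C)(C)C[C@H](O[Si](C)(C)C(C)(C)C)[C@H]1O[Si](C)(C)C(C)(C)C | intermediate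
6 | but-2-yn-1-ol | CC#CCO | starting material
7 | tert-butyl(but-2-yn-1-yloxy)dimethylsilane | CC#CCO[Si](C)(C)C(C)(C)C | intermediate
8 | alkenylzirconocene chloride (Zr on C3, trans to CH2OTBS; cyclopentadienyl drawn σ-bonded) | C/C(=C\CO[Si](C)(C)C(C)(C)C)[Zr](Cl)(C1C=CC=C1)C1C=CC=C1 | intermediate
9 | (E)-tert-butyl[(3-iodobut-2-en-1-yl)oxy]dimethylsilane | I/C(C)=C/CO[Si](C)(C)C(C)(C)C | intermediate
10 | vinyllithium from 9 (Li trans to CH2OTBS) | [Li]/C(C)=C/CO[Si](C)(C)C(C)(C)C | intermediate
11 | (2E)-1-[(3S,4S)-3,4-bis(TBS-oxy)-2,6,6-trimethylcyclohex-1-en-1-yl]-4-(TBS-oxy)-2-methylbut-2-en-1-ol (carbinol epimers) | CC1=C(C(O)/C(C)=C/CO[Si](C)(C)C(C)(C)C)C(C)(C)C[C@H](O[Si](C)(C)C(C)(C)C)[C@H]1O[Si](C)(C)C(C)(C)C | intermediate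
12 | (2E)-1-[(3S,4S)-3,4-bis(TBS-oxy)-2,6,6-trimethylcyclohex-1-en-1-yl]-4-(TBS-oxy)-2-methylbut-2-en-1-one (key-step precursor) | CC1=C(C(=O)/C(C)=C/CO[Si](C)(C)C(C)(C)C)C(C)(C)C[C@H](O[Si](C)(C)C(C)(C)C)[C@H]1O[Si](C)(C)C(C)(C)C | intermediate
13 | trimethylsilyldiazomethane | C[Si](C)(C)C=[N+]=[N-] | starting material
14 | lithio(trimethylsilyl)diazomethane | C[Si](C)(C)C([Li])=[N+]=[N-] | intermediate
15 | diazoalkene from 12 | CC1=C(C(=C=[N+]=[N-])/C(C)=C/CO[Si](C)(C)C(C)(C)C)C(C)(C)C[C@H](O[Si](C)(C)C(C)(C)C)[C@H]1O[Si](C)(C)C(C)(C)C | intermediate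
16 | alkylidene carbene | CC1=C(C(=[C])/C(C)=C/CO[Si](C)(C)C(C)(C)C)C(C)(C)C[C@H](O[Si](C)(C)C(C)(C)C)[C@H]1O[Si](C)(C)C(C)(C)C | intermediate
17 | tris-TBS acetylenic C15 enyne (key-step product) | CC1=C(C#C/C(C)=C/CO[Si](C)(C)C(C)(C)C)C(C)(C)C[C@H](O[Si](C)(C)C(C)(C)C)[C@H]1O[Si](C)(C)C(C)(C)C | intermediate
18 | (2E)-5-[(3S,4S)-3,4-bis(TBS-oxy)-2,6,6-trimethylcyclohex-1-en-1-yl]-3-methylpent-2-en-4-yn-1-ol | CC1=C(C#C/C(C)=C/CO)C(C)(C)C[C@H](O[Si](C)(C)C(C)(C)C)[C@H]1O[Si](C)(C)C(C)(C)C | intermediate
19 | acetylenic C15 allylic bromide | CC1=C(C#C/C(C)=C/CBr)C(C)(C)C[C@H](O[Si](C)(C)C(C)(C)C)[C@H]1O[Si](C)(C)C(C)(C)C | intermediate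
20 | acetylenic C15 triphenylphosphonium bromide | CC1=C(C#C/C(C)=C/C[P+](c2ccccc2)(c2ccccc2)c2ccccc2)C(C)(C)C[C@H](O[Si](C)(C)C(C)(C)C)[C@H]1O[Si](C)(C)C(C)(C)C.[Br-] | intermediate
21 | (2E,4E,6E)-2,7-dimethylocta-2,4,6-trienedial | O=C/C(C)=C/C=C/C=C(C)/C=O | starting material
22 | acetylenic C15 phosphonium ylide | CC1=C(C#C/C(C)=C/C=P(c2ccccc2)(c2ccccc2)c2ccccc2)C(C)(C)C[C@H](O[Si](C)(C)C(C)(C)C)[C@H]1O[Si](C)(C)C(C)(C)C | intermediate
23 | acetylenic C25 aldehyde, (2E,4E,6E,8E,10E)-13-[ring]-2,7,11-trimethyltrideca-2,4,6,8,10-pentaen-12-ynal | CC1=C(C#C/C(C)=C/C=C/C(C)=C/C=C/C=C(C)/C=O)C(C)(C)C[C@H](O[Si](C)(C)C(C)(C)C)[C@H]1O[Si](C)(C)C(C)(C)C | intermediate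
24 | triethyl 3-methyl-4-phosphonocrotonate (ethyl (E)-4-(diethoxyphosphoryl)-3-methylbut-2-enoate) | CCOC(=O)/C=C(C)/CP(=O)(OCC)OCC | starting material
25 | lithiated phosphonate | CCOC(=O)/C=C(C)/C([Li])P(=O)(OCC)OCC | intermediate
26 | ethyl (2E,4E)-5-[(3S,4S)-3,4-bis(TBS-oxy)-2,6,6-trimethylcyclohex-1-en-1-yl]-3-methylpenta-2,4-dienoate | CC1=C(/C=C/C(C)=C/C(=O)OCC)C(C)(C)C[C@H](O[Si](C)(C)C(C)(C)C)[C@H]1O[Si](C)(C)C(C)(C)C | intermediate
27 | (2E,4E)-5-[(3S,4S)-3,4-bis(TBS-oxy)-2,6,6-trimethylcyclohex-1-en-1-yl]-3-methylpenta-2,4-dien-1-ol | CC1=C(/C=C/C(C)=C/CO)C(C)(C)C[C@H](O[Si](C)(C)C(C)(C)C)[C@H]1O[Si](C)(C)C(C)(C)C | intermediate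
28 | olefinic C15 allylic bromide | CC1=C(/C=C/C(C)=C/CBr)C(C)(C)C[C@H](O[Si](C)(C)C(C)(C)C)[C@H]1O[Si](C)(C)C(C)(C)C | intermediate
29 | olefinic C15 triphenylphosphonium bromide | CC1=C(/C=C/C(C)=C/C[P+](c2ccccc2)(c2ccccc2)c2ccccc2)C(C)(C)C[C@H](O[Si](C)(C)C(C)(C)C)[C@H]1O[Si](C)(C)C(C)(C)C.[Br-] | intermediate
30 | olefinic C15 phosphonium ylide | CC1=C(/C=C/C(C)=C/C=P(c2ccccc2)(c2ccccc2)c2ccccc2)C(C)(C)C[C@H](O[Si](C)(C)C(C)(C)C)[C@H]1O[Si](C)(C)C(C)(C)C | intermediate
31 | (3S,4S,3'S,4'S)-3,4,3',4'-tetrakis(TBS-oxy)-7,8-didehydro-β,β-carotene (all-E) | CC1=C(C#C/C(C)=C/C=C/C(C)=C/C=C/C=C(C)/C=C/C=C(C)/C=C/C2=C(C)[C@H](O[Si](C)(C)C(C)(C)C)[C@@H](O[Si](C)(C)C(C)(C)C)CC2(C)C)C(C)(C)C[C@H](O[Si](C)(C)C(C)(C)C)[C@H]1O[Si](C)(C)C(C)(C)C | intermediate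
32 | (3S,4S,3'S,4'S)-7,8-didehydro-β,β-carotene-3,4,3',4'-tetrol (all-E) | CC1=C(C#C/C(C)=C/C=C/C(C)=C/C=C/C=C(C)/C=C/C=C(C)/C=C/C2=C(C)[C@H](O)[C@@H](O)CC2(C)C)C(C)(C)C[C@H](O)[C@H]1O | target

**Step count**

Total: 19 steps. Longest linear sequence: 13 steps (steps 1, 2, 3, 4, 7, 8, 9, 10, 11, 12, 13, 18, 19, from safranal).

**Steps most likely to fail**

1. Step 9 (carbene shift). The bulky lithiated diazo reagent may add too slowly to a carbonyl group flanked by the C1 gem-dimethyl group, the C5 methyl group and the α-methyl group, so that ketone is returned. The anion may instead deprotonate a γ-position or add to or cyclo-add across the enone. The carbene may also be diverted into C–H insertion before the alkenyl group shifts. Fallback: set out from aldehyde 5 and iodide 9 and place the one-carbon homologation on the aldehyde, where the migrating group is hydrogen. Corey–Fuchs olefination of 5 (CBr4, PPh3, CH2Cl2, 0 °C) should give the 1,1-dibromoalkene F1. Treatment with n-BuLi (2.2 equiv, THF, −78 °C, then H2O) should give the ring ethynyl compound F2 through the 1,2-hydrogen shift of the bromovinylidene carbenoid. Sonogashira coupling of F2 with 9 (Pd(PPh3)4, zerovalent palladium, CuI, Et3N, rt) then joins C8 to C9 at the unhindered alkenyl iodide carbon with retention of the E geometry. The fallback comes back to the route at 17.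

2. Step 13 (first Wittig reaction). The delocalised acetylenic ylide may lose the 9E geometry by rotation about C9–C10. Both formyl groups of the dialdehyde may react. The new C11=C12 bond may form with a large share of Z isomer that cannot be isomerised without also scrambling C9=C10. Fallback: reverse the polarity at C11=C12 so that the acetylenic half never passes through an ylide; it sets out from 18, 29 and 21. MnO2 (CH2Cl2, rt) should oxidise 18 to the enynal F3. Wittig reaction of 29 with excess 21 (NaOMe, CH2Cl2) should give the olefinic C25 aldehyde F4. NaBH4 (MeOH/THF, 0 °C) reduces F4 to the C25 alcohol F5. PPh3·HBr (MeOH/CH2Cl2, 0 °C, short contact) gives the C25 phosphonium bromide F6, the pentaenyl carbinol ionising far more readily than the ring ethers, as in retinol-type alcohols. Wittig reaction of F6 with F3 (NaOMe, CH2Cl2, 0 °C) then forms C11=C12 from a chain ylide that relaxes towards all-E. The fallback comes back to the route at 31.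

3. Step 7 (vinyllithium addition). The hindered α-branched vinyllithium may fail to add to the shielded aldehyde, or it may act as a base. Removal of C4–H followed by vinylogous β-elimination of the C3 silyloxy group would destroy the ring stereocentres. Fallback: a non-basic Nozaki–Hiyama–Kishi coupling of 9 with 5 (CrCl2, divalent chromium, in excess with NiCl2, divalent nickel, 1 mol %, DMF/THF, rt). The alkenylchromium species adds chemoselectively to aldehydes and does not deprotonate them. The fallback sets out from 9 and 5, makes no new compound (F0) and comes back to the route at 11.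

**Further compounds**

F1 | step 9 | (3S,4S)-3,4-bis(TBS-oxy)-1-(2,2-dibromoethenyl)-2,6,6-trimethylcyclohex-1-ene | CC1=C(C=C(Br)Br)C(C)(C)C[C@H](O[Si](C)(C)C(C)(C)C)[C@H]1O[Si](C)(C)C(C)(C)C
F2 | step 9 | (3S,4S)-3,4-bis(TBS-oxy)-1-ethynyl-2,6,6-trimethylcyclohex-1-ene | CC1=C(C#C)C(C)(C)C[C@H](O[Si](C)(C)C(C)(C)C)[C@H]1O[Si](C)(C)C(C)(C)C
F3 | step 13 | (2E)-5-[(3S,4S)-3,4-bis(TBS-oxy)-2,6,6-trimethylcyclohex-1-en-1-yl]-3-methylpent-2-en-4-ynal | CC1=C(C#C/C(C)=C/C=O)C(C)(C)C[C@H](O[Si](C)(C)C(C)(C)C)[C@H]1O[Si](C)(C)C(C)(C)C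
F4 | step 13 | olefinic C25 aldehyde, (2E,4E,6E,8E,10E,12E)-13-[(3S,4S)-3,4-bis(TBS-oxy)-2,6,6-trimethylcyclohex-1-en-1-yl]-2,7,11-trimethyltrideca-2,4,6,8,10,12-hexaenal | CC1=C(/C=C/C(C)=C/C=C/C(C)=C/C=C/C=C(C)/C=O)C(C)(C)C[C@H](O[Si](C)(C)C(C)(C)C)[C@H]1O[Si](C)(C)C(C)(C)C
F5 | step 13 | olefinic C25 alcohol | CC1=C(/C=C/C(C)=C/C=C/C(C)=C/C=C/C=C(C)/CO)C(C)(C)C[C@H](O[Si](C)(C)C(C)(C)C)[C@H]1O[Si](C)(C)C(C)(C)C
F6 | step 13 | olefinic C25 triphenylphosphonium bromide | CC1=C(/C=C/C(C)=C/C=C/C(C)=C/C=C/C=C(C)/C[P+](c2ccccc2)(c2ccccc2)c2ccccc2)C(C)(C)C[C@H](O[Si](C)(C)C(C)(C)C)[C@H]1O[Si](C)(C)C(C)(C)C.[Br-]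
F0 | step 7 | none | none
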